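**Retrosynthetic overview**

- The target is a biflavone ether: unit 1 is a 5,7-dihydroxy-4'-methoxyflavone carrying an aryl ether at C8, and unit 2 is a 5,7-dihydroxyflavone joined through C4' of its ring B. The strategy rests on that ring B of unit 2, a para-phenylene whose only substituents are the ether oxygen (C4') and the pyranone carbon C2 (on C1').
- Ring B of unit 2 is disconnected to methyl coumalate 12 and aryl ethynyl ether 11 by a (4+2) cycloaddition with loss of CO2. 11 comes from the Dakin phenol 5 and trichloroethylene, so the crowded C8 oxygen is vinylated, not arylated.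
- The pyranone of unit 2 is disconnected by Baker-Venkataraman rearrangement and cyclodehydration to acid 15 and acetophenone 17.
- The pyranone of unit 1 is disconnected by a Ruhemann annulation: O1-C2 by oxa-Michael addition of phenol 21 to arylpropiolate 24, and C4-C4a by Friedel-Crafts acylation. Debenzylation is last.
- Order of ring formation: ring B of unit 2 (step 6), pyranone of unit 2 (step 11), pyranone of unit 1 (step 14). Both rings A come from the phloroglucinol starting materials.

Key step: step 6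

Remark on the chemistry: the target has no stereocentre. The only stereo elements on the way are the E alkene of 8, the Z alkene of 25 to 27 (its geometry is not critical) and the two bridgehead centres of racemic 13, which vanish in the same step.

**Route**

Step 1
Reactants: 1 2,4,6-trihydroxybenzaldehyde
Product: 2 2,4-bis(benzyloxy)-6-hydroxybenzaldehyde
Conditions: BnBr (2.1 equiv), K2CO3, DMF, rt
Reagents that add atoms: benzyl bromide, BrCc1ccccc1
Why: Williamson etherification should stop at the 2,4-dibenzyl ether because the remaining hydroxyl is hydrogen-bonded to the aldehyde and is the least nucleophilic.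

Step 2
Reactants: 2 2,4-bis(benzyloxy)-6-hydroxybenzaldehyde
Product: 3 2,4-bis(benzyloxy)-6-(methoxymethoxy)benzaldehyde
Conditions: NaH, DMF, 0 °C; MOMCl, 0 °C to rt
Reagents that add atoms: chloromethyl methyl ether, COCCl
Why: Williamson-type O-alkylation of the sodium phenoxide with MOMCl overcomes the chelation and installs an acetal that survives base, organolithium and heat.

Step 3
Reactants: 3 2,4-bis(benzyloxy)-6-(methoxymethoxy)benzaldehyde
Product: 5 2,4-bis(benzyloxy)-6-(methoxymethoxy)phenol, via aryl formate 4 (not isolated)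
Conditions: mCPBA, CH2Cl2, 0 °C to rt; aqueous Na2S2O3/NaHCO3 wash; then K2CO3 (cat.), MeOH, rt, under N2
Reagents that add atoms: mCPBA, OOC(=O)c1cccc(Cl)c1
Why: In this Dakin-type Baeyer-Villiger oxidation the trialkoxyaryl group migrates in preference to hydrogen to give formate 4, and base-catalysed methanolysis releases the phenol.

Step 4
Reactants: 5 2,4-bis(benzyloxy)-6-(methoxymethoxy)phenol; 6 trichloroethylene
Product: 8 1,5-bis(benzyloxy)-2-{[(E)-1,2-dichloroethenyl]oxy}-3-(methoxymethoxy)benzene, via dichloroacetylene 7 (not isolated)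
Conditions: K2CO3, DMF, 70 °C
Reagents that add atoms: none
Why: This is an elimination-addition vinylation: the base dehydrochlorinates 6 to the small linear electrophile 7, the phenoxide adds despite its two ortho substituents, and anti protonation sets the E geometry.

Step 5
Reactants: 8 1,5-bis(benzyloxy)-2-{[(E)-1,2-dichloroethenyl]oxy}-3-(methoxymethoxy)benzene
Product: 11 1,5-bis(benzyloxy)-2-(ethynyloxy)-3-(methoxymethoxy)benzene, via chloroalkynyl ether 9 (not isolated), via lithium aryloxyacetylide 10 (not isolated)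
Conditions: n-BuLi (2.2 equiv), THF, -78 °C; then H2O, -78 to 0 °C; crude product used at once
Reagents that add atoms: none
Why: This is the dichlorovinyl ether to ynol ether conversion: vinylic deprotonation and loss of chloride give 9, chlorine-lithium exchange gives 10, and water protonates it; at -78 °C these steps should outrun ring or benzylic lithiation.

Step 6
Reactants: 11 1,5-bis(benzyloxy)-2-(ethynyloxy)-3-(methoxymethoxy)benzene; 12 methyl coumalate
Product: 14 methyl 4-[2,4-bis(benzyloxy)-6-(methoxymethoxy)phenoxy]benzoate, via bicyclic lactone 13 (not isolated)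
Conditions: 12 (1.5 equiv), toluene, 100 °C, sealed tube, Ar
Reagents that add atoms: none
Why: The electron-poor pyrone diene of 12 (C3 to C6) and the electron-rich alkyne of 11 combine in an asynchronous inverse-electron-demand (4+2) cycloaddition, in which the nucleophilic terminal alkyne carbon bonds to C6 and the oxygen-bearing carbon to C3, giving the 2-oxabicyclo[2.2.2]octadienone 13. Retro-(4+2) loss of CO2 from 13 then aromatises the new ring, so the six-membered carbocycle is closed by an intermolecular cycloaddition that forms two C-C bonds, not by a cyclisation. The closest known reaction type is the inverse-demand Diels-Alder/decarboxylation of methyl coumalate with ketene acetals, enol ethers, ynamines and other electron-rich alkynes to para-substituted benzoates. No stereocentre is created in 14, since the two bridgehead centres of racemic 13 are lost on aromatisation. The step needs para over meta regioselectivity, which is secured by matching the largest LUMO coefficient of the coumalate (C6, beta to the ester and delta to the lactone carbonyl) with the largest HOMO coefficient of the ynol ether (its terminal carbon). Both ortho positions of the aryloxy group are substituted, which blocks sigmatropic and benzofuran-forming side paths and should slow oligomerisation of the ynol ether.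

Step 7
Reactants: 14 methyl 4-[2,4-bis(benzyloxy)-6-(methoxymethoxy)phenoxy]benzoate
Product: 15 4-[2,4-bis(benzyloxy)-6-(methoxymethoxy)phenoxy]benzoic acid
Conditions: LiOH, THF/MeOH/H2O, 50 °C; then 1 M HCl to pH 4, 0 °C
Reagents that add atoms: lithium hydroxide, [Li+].[OH-]
Why: Saponification of the unhindered methyl benzoate is done before any flavone exists, and the benzyl ethers, MOM acetal and diaryl ether are inert to hydroxide.

Step 8
Reactants: 16 2,4,6-trihydroxyacetophenone
Product: 17 1-[2,4-bis(benzyloxy)-6-hydroxyphenyl]ethan-1-one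
Conditions: BnBr (2.1 equiv), K2CO3, DMF, rt
Reagents that add atoms: benzyl bromide, BrCc1ccccc1
Why: Williamson etherification spares the hydroxyl chelated to the acetyl group, which is the one needed for the ester of step 9.

Step 9
Reactants: 15 4-[2,4-bis(benzyloxy)-6-(methoxymethoxy)phenoxy]benzoic acid; 17 1-[2,4-bis(benzyloxy)-6-hydroxyphenyl]ethan-1-one
Product: 18 2-acetyl-3,5-bis(benzyloxy)phenyl 4-[2,4-bis(benzyloxy)-6-(methoxymethoxy)phenoxy]benzoate
Conditions: DCC, DMAP (cat.), CH2Cl2, 0 °C to rt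
Reagents that add atoms: none
Why: Steglich esterification acylates the chelated phenol through the acylpyridinium ion under neutral conditions, so no HCl is formed and the MOM acetal is safe.

Step 10
Reactants: 18 2-acetyl-3,5-bis(benzyloxy)phenyl 4-[2,4-bis(benzyloxy)-6-(methoxymethoxy)phenoxy]benzoate
Product: 19 1-[2,4-bis(benzyloxy)-6-hydroxyphenyl]-3-{4-[2,4-bis(benzyloxy)-6-(methoxymethoxy)phenoxy]phenyl}propane-1,3-dione
Conditions: KOtBu (2.2 equiv), THF, 0 °C to rt; then AcOH
Reagents that add atoms: none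
Why: In the Baker-Venkataraman rearrangement the methyl ketone enolate attacks the neighbouring aryl ester through a six-membered transition state and the aroyl group moves from oxygen to carbon.

Step 11
Reactants: 19 1-[2,4-bis(benzyloxy)-6-hydroxyphenyl]-3-{4-[2,4-bis(benzyloxy)-6-(methoxymethoxy)phenoxy]phenyl}propane-1,3-dione
Product: 21 5,7-bis(benzyloxy)-2-{4-[2,4-bis(benzyloxy)-6-hydroxyphenoxy]phenyl}-4H-chromen-4-one, via MOM-protected flavone 20 (not isolated)
Conditions: conc. HCl (cat.), MeOH/THF, 50 °C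
Reagents that add atoms: none
Why: Acid-catalysed cyclodehydration of the o-hydroxyaryl 1,3-diketone closes the pyranone of unit 2 to give 20, and continued acid methanolysis of the MOM acetal frees the one phenol needed for the second annulation.

Step 12
Reactants: 22 1-ethynyl-4-methoxybenzene
Product: 24 tert-butyl 3-(4-methoxyphenyl)prop-2-ynoate, via lithium arylacetylide 23 (not isolated)
Conditions: n-BuLi, THF, -78 °C; Boc2O, -78 °C to rt; H2O
Reagents that add atoms: di-tert-butyl dicarbonate, CC(C)(C)OC(=O)OC(=O)OC(C)(C)C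
Why: Acylation of the lithium acetylide with Boc2O gives the tert-butyl ynoate, whose hindered ester resists a second addition and can later be removed by acid alone.

Step 13
Reactants: 21 5,7-bis(benzyloxy)-2-{4-[2,4-bis(benzyloxy)-6-hydroxyphenoxy]phenyl}-4H-chromen-4-one; 24 tert-butyl 3-(4-methoxyphenyl)prop-2-ynoate
Product: 25 tert-butyl (Z)-3-(2-{4-[5,7-bis(benzyloxy)-4-oxo-4H-chromen-2-yl]phenoxy}-3,5-bis(benzyloxy)phenoxy)-3-(4-methoxyphenyl)prop-2-enoate
Conditions: Cs2CO3 (0.3 equiv), DMF, 80 °C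
Reagents that add atoms: none
Why: This oxa-Michael addition of the phenoxide to the ynoate (first stage of the Ruhemann flavone synthesis) fixes the O1-C2 bond without regiochemical ambiguity, and anti addition should favour the Z alkene.

Step 14
Reactants: 25 tert-butyl (Z)-3-(2-{4-[5,7-bis(benzyloxy)-4-oxo-4H-chromen-2-yl]phenoxy}-3,5-bis(benzyloxy)phenoxy)-3-(4-methoxyphenyl)prop-2-enoate
Product: 28 5,7-bis(benzyloxy)-8-{4-[5,7-bis(benzyloxy)-4-oxo-4H-chromen-2-yl]phenoxy}-2-(4-methoxyphenyl)-4H-chromen-4-one, via acrylic acid 26 (not isolated), via mixed anhydride 27 (not isolated)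
Conditions: TFA, CH2Cl2, 0 °C to rt; then TFAA, 0 °C to rt
Reagents that add atoms: none
Why: Acidolysis of the tert-butyl ester gives 26, TFAA turns it into 27, and an intramolecular Friedel-Crafts acylation closes the pyranone at the only free position ortho to the vinyloxy oxygen, which two benzyloxy groups activate, while acid equilibrates the push-pull alkene so both geometries converge.

Step 15
Reactants: 28 5,7-bis(benzyloxy)-8-{4-[5,7-bis(benzyloxy)-4-oxo-4H-chromen-2-yl]phenoxy}-2-(4-methoxyphenyl)-4H-chromen-4-one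
Product: 29 5,7-dihydroxy-8-[4-(5,7-dihydroxy-4-oxo-4H-chromen-2-yl)phenoxy]-2-(4-methoxyphenyl)-4H-chromen-4-one
Conditions: H2 (1 atm), Pd/C (10 wt %), THF/MeOH, rt
Reagents that add atoms: none
Why: Hydrogenolysis removes the four benzyl ethers while the diaryl ether, the methyl ether and the flavone C2-C3 double bonds should stay intact at 1 atm if the reaction is stopped at full debenzylation.

**Compound list**

1 | 2,4,6-trihydroxybenzaldehyde | O=Cc1c(O)cc(O)cc1O | starting material
2 | 2,4-bis(benzyloxy)-6-hydroxybenzaldehyde | O=Cc1c(O)cc(OCc2ccccc2)cc1OCc1ccccc1 | intermediate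
3 | 2,4-bis(benzyloxy)-6-(methoxymethoxy)benzaldehyde | O=Cc1c(OCOC)cc(OCc2ccccc2)cc1OCc1ccccc1 | intermediate
4 | 2,4-bis(benzyloxy)-6-(methoxymethoxy)phenyl formate | O=COc1c(OCOC)cc(OCc2ccccc2)cc1OCc1ccccc1 | intermediate
5 | 2,4-bis(benzyloxy)-6-(methoxymethoxy)phenol | Oc1c(OCOC)cc(OCc2ccccc2)cc1OCc1ccccc1 | intermediate
6 | trichloroethylene | ClC=C(Cl)Cl | starting material
7 | dichloroacetylene | ClC#CCl | intermediate
8 | 1,5-bis(benzyloxy)-2-{[(E)-1,2-dichloroethenyl]oxy}-3-(methoxymethoxy)benzene | Cl/C=C(/Cl)Oc1c(OCOC)cc(OCc2ccccc2)cc1OCc1ccccc1 | intermediate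
9 | 1,5-bis(benzyloxy)-2-[(chloroethynyl)oxy]-3-(methoxymethoxy)benzene | ClC#COc1c(OCOC)cc(OCc2ccccc2)cc1OCc1ccccc1 | intermediate
10 | lithium 2-[2,4-bis(benzyloxy)-6-(methoxymethoxy)phenoxy]ethynide | [Li]C#COc1c(OCOC)cc(OCc2ccccc2)cc1OCc1ccccc1 | intermediate
11 | 1,5-bis(benzyloxy)-2-(ethynyloxy)-3-(methoxymethoxy)benzene | C#COc1c(OCOC)cc(OCc2ccccc2)cc1OCc1ccccc1 | intermediate
12 | methyl coumalate | COC(=O)c1ccc(=O)oc1 | starting material
13 | methyl 5-[2,4-bis(benzyloxy)-6-(methoxymethoxy)phenoxy]-3-oxo-2-oxabicyclo[2.2.2]octa-5,7-diene-7-carboxylate (racemic, one enantiomer drawn) | O=C1O[C@H]2C=C(Oc3c(OCOC)cc(OCc4ccccc4)cc3OCc3ccccc3)[C@@H]1C=C2C(=O)OC | intermediate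
14 | methyl 4-[2,4-bis(benzyloxy)-6-(methoxymethoxy)phenoxy]benzoate | COC(=O)c1ccc(Oc2c(OCOC)cc(OCc3ccccc3)cc2OCc2ccccc2)cc1 | intermediate
15 | 4-[2,4-bis(benzyloxy)-6-(methoxymethoxy)phenoxy]benzoic acid | OC(=O)c1ccc(Oc2c(OCOC)cc(OCc3ccccc3)cc2OCc2ccccc2)cc1 | intermediate
16 | 2,4,6-trihydroxyacetophenone | CC(=O)c1c(O)cc(O)cc1O | starting material
17 | 1-[2,4-bis(benzyloxy)-6-hydroxyphenyl]ethan-1-one | CC(=O)c1c(O)cc(OCc2ccccc2)cc1OCc1ccccc1 | intermediate
18 | 2-acetyl-3,5-bis(benzyloxy)phenyl 4-[2,4-bis(benzyloxy)-6-(methoxymethoxy)phenoxy]benzoate | CC(=O)c1c(OC(=O)c2ccc(Oc3c(OCOC)cc(OCc4ccccc4)cc3OCc3ccccc3)cc2)cc(OCc2ccccc2)cc1OCc1ccccc1 | intermediate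
19 | 1-[2,4-bis(benzyloxy)-6-hydroxyphenyl]-3-{4-[2,4-bis(benzyloxy)-6-(methoxymethoxy)phenoxy]phenyl}propane-1,3-dione | O=C(CC(=O)c1ccc(Oc2c(OCOC)cc(OCc3ccccc3)cc2OCc2ccccc2)cc1)c1c(O)cc(OCc2ccccc2)cc1OCc1ccccc1 | intermediate
20 | 5,7-bis(benzyloxy)-2-{4-[2,4-bis(benzyloxy)-6-(methoxymethoxy)phenoxy]phenyl}-4H-chromen-4-one | COCOc1cc(OCc2ccccc2)cc(OCc2ccccc2)c1Oc1ccc(-c2cc(=O)c3c(OCc4ccccc4)cc(OCc4ccccc4)cc3o2)cc1 | intermediate
21 | 5,7-bis(benzyloxy)-2-{4-[2,4-bis(benzyloxy)-6-hydroxyphenoxy]phenyl}-4H-chromen-4-one | Oc1cc(OCc2ccccc2)cc(OCc2ccccc2)c1Oc1ccc(-c2cc(=O)c3c(OCc4ccccc4)cc(OCc4ccccc4)cc3o2)cc1 | intermediate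
22 | 1-ethynyl-4-methoxybenzene | C#Cc1ccc(OC)cc1 | starting material
23 | lithium (4-methoxyphenyl)ethynide | [Li]C#Cc1ccc(OC)cc1 | intermediate
24 | tert-butyl 3-(4-methoxyphenyl)prop-2-ynoate | CC(C)(C)OC(=O)C#Cc1ccc(OC)cc1 | intermediate
25 | tert-butyl (Z)-3-(2-{4-[5,7-bis(benzyloxy)-4-oxo-4H-chromen-2-yl]phenoxy}-3,5-bis(benzyloxy)phenoxy)-3-(4-methoxyphenyl)prop-2-enoate | CC(C)(C)OC(=O)/C=C(\Oc1cc(OCc2ccccc2)cc(OCc2ccccc2)c1Oc1ccc(-c2cc(=O)c3c(OCc4ccccc4)cc(OCc4ccccc4)cc3o2)cc1)c1ccc(OC)cc1 | intermediate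
26 | (Z)-3-(2-{4-[5,7-bis(benzyloxy)-4-oxo-4H-chromen-2-yl]phenoxy}-3,5-bis(benzyloxy)phenoxy)-3-(4-methoxyphenyl)prop-2-enoic acid | OC(=O)/C=C(\Oc1cc(OCc2ccccc2)cc(OCc2ccccc2)c1Oc1ccc(-c2cc(=O)c3c(OCc4ccccc4)cc(OCc4ccccc4)cc3o2)cc1)c1ccc(OC)cc1 | intermediate
27 | mixed anhydride of acid 26 with trifluoroacetic acid | O=C(OC(=O)C(F)(F)F)/C=C(\Oc1cc(OCc2ccccc2)cc(OCc2ccccc2)c1Oc1ccc(-c2cc(=O)c3c(OCc4ccccc4)cc(OCc4ccccc4)cc3o2)cc1)c1ccc(OC)cc1 | intermediate
28 | 5,7-bis(benzyloxy)-8-{4-[5,7-bis(benzyloxy)-4-oxo-4H-chromen-2-yl]phenoxy}-2-(4-methoxyphenyl)-4H-chromen-4-one | COc1ccc(-c2cc(=O)c3c(OCc4ccccc4)cc(OCc4ccccc4)c(Oc4ccc(-c5cc(=O)c6c(OCc7ccccc7)cc(OCc7ccccc7)cc6o5)cc4)c3o2)cc1 | intermediate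
29 | 5,7-dihydroxy-8-[4-(5,7-dihydroxy-4-oxo-4H-chromen-2-yl)phenoxy]-2-(4-methoxyphenyl)-4H-chromen-4-one | COc1ccc(-c2cc(=O)c3c(O)cc(O)c(Oc4ccc(-c5cc(=O)c6c(O)cc(O)cc6o5)cc4)c3o2)cc1 | target

**Step count**

Total: 15 steps. Longest linear sequence: 13 steps (steps 1 to 7, 9 to 11 and 13 to 15); steps 8 and 12 are one-step side branches.

**Steps most likely to fail**

1. Step 6. Thermal oligomerisation of the terminal ynol ether may outrun the cycloaddition, or some of the meta regioisomer may form. Fallback: setting out from phenol 5, nucleophilic aromatic substitution on 4-fluorobenzaldehyde (K2CO3, DMF, 110 °C) would give 4-[2,4-bis(benzyloxy)-6-(methoxymethoxy)phenoxy]benzaldehyde F1. Pinnick oxidation (NaClO2, NaH2PO4, 2-methyl-2-butene, t-BuOH/H2O) would bring the sequence back to the route at acid 15, bypassing steps 4 to 7.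

2. Step 5. The terminal aryl ynol ether may be lost by hydration or oligomerisation during quench and handling. Fallback: setting out from 8, the acetylide 10 formed as in step 5 would be quenched with chlorotrimethylsilane instead of water to give {[2,4-bis(benzyloxy)-6-(methoxymethoxy)phenoxy]ethynyl}trimethylsilane F2, a silyl-capped ynol ether that can be chromatographed and stored. Desilylation with K2CO3 (cat.) in MeOH/THF at 0 °C directly before the cycloaddition would come back to the route at 11.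

3. Step 14. Acid cleavage of the aryl vinyl ether, or loss and transfer of benzyl groups, may compete with ring closure. Fallback: setting out from phenol 21 (bypassing steps 13 and 14), magnesium-mediated ortho-formylation (MgCl2, Et3N, paraformaldehyde, MeCN, reflux) would give 4,6-bis(benzyloxy)-3-{4-[5,7-bis(benzyloxy)-4-oxo-4H-chromen-2-yl]phenoxy}-2-hydroxybenzaldehyde F3, since only one position ortho to the hydroxyl is free. Addition of lithium acetylide 23 (3 equiv, THF, -78 °C) would give the racemic propargylic alcohol 1-(4,6-bis(benzyloxy)-3-{4-[5,7-bis(benzyloxy)-4-oxo-4H-chromen-2-yl]phenoxy}-2-hydroxyphenyl)-3-(4-methoxyphenyl)prop-2-yn-1-ol F4. Oxidation with MnO2 in CH2Cl2 would give the o-hydroxyaryl ynone 1-(4,6-bis(benzyloxy)-3-{4-[5,7-bis(benzyloxy)-4-oxo-4H-chromen-2-yl]phenoxy}-2-hydroxyphenyl)-3-(4-methoxyphenyl)prop-2-yn-1-one F5. Amine-mediated 6-endo cyclisation (Et2NH, EtOH, reflux) would come back to the route at 28.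

**Further compounds**

F1 | step 6 | 4-[2,4-bis(benzyloxy)-6-(methoxymethoxy)phenoxy]benzaldehyde | O=Cc1ccc(Oc2c(OCOC)cc(OCc3ccccc3)cc2OCc2ccccc2)cc1
F2 | step 5 | {[2,4-bis(benzyloxy)-6-(methoxymethoxy)phenoxy]ethynyl}trimethylsilane | C[Si](C)(C)C#COc1c(OCOC)cc(OCc2ccccc2)cc1OCc1ccccc1
F3 | step 14 | 4,6-bis(benzyloxy)-3-{4-[5,7-bis(benzyloxy)-4-oxo-4H-chromen-2-yl]phenoxy}-2-hydroxybenzaldehyde | O=Cc1c(O)c(Oc2ccc(-c3cc(=O)c4c(OCc5ccccc5)cc(OCc5ccccc5)cc4o3)cc2)c(OCc2ccccc2)cc1OCc1ccccc1
F4 | step 14 | 1-(4,6-bis(benzyloxy)-3-{4-[5,7-bis(benzyloxy)-4-oxo-4H-chromen-2-yl]phenoxy}-2-hydroxyphenyl)-3-(4-methoxyphenyl)prop-2-yn-1-ol (racemic) | OC(C#Cc1ccc(OC)cc1)c1c(O)c(Oc2ccc(-c3cc(=O)c4c(OCc5ccccc5)cc(OCc5ccccc5)cc4o3)cc2)c(OCc2ccccc2)cc1OCc1ccccc1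
F5 | step 14 | 1-(4,6-bis(benzyloxy)-3-{4-[5,7-bis(benzyloxy)-4-oxo-4H-chromen-2-yl]phenoxy}-2-hydroxyphenyl)-3-(4-methoxyphenyl)prop-2-yn-1-one | O=C(C#Cc1ccc(OC)cc1)c1c(O)c(Oc2ccc(-c3cc(=O)c4c(OCc5ccccc5)cc(OCc5ccccc5)cc4o3)cc2)c(OCc2ccccc2)cc1OCc1ccccc1
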